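**Retrosynthetic overview**
1. Target 31 ⇐ O-methylation of hydroxyquinone 30 ⇐ (KSO3)2NO oxidation of the 5-alkyl-4-methylresorcinol 29.
2. The only ring is formed once: the open 2-methyl-3,5,7-trioxo acid 27 (a tetraketide) closes by C2→C7 aldol addition and loses CO2, the fold used by alkylresorcinol-forming polyketide synthases; 27 is released in the flask from pyranone 26.
3. 26 ⇐ Claisen acylation of the dianion of 4-hydroxy-3,6-dimethyl-2-pyranone 24 with fatty ester 23.
4. 23 ⇐ B-alkyl Suzuki coupling of alkene 20 with methyl 7-bromoheptanoate 21; 20 ⇐ Zweifel vinylation of boronic ester 17.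
5. 17 ⇐ boronic ester 7 (from (S)-1-bromo-2-methylbutane) by three insertions of one chiral CH(CH3) carbenoid (from stannane 4), alternating with CH2 insertions.

Assumption: 4-hydroxy-3,6-dimethyl-2H-pyran-2-one (24), (S)-1-bromo-2-methylbutane (5) and (+)-sparteine are bought as catalogue chemicals.

**Route**

Step 1
Reactants: 1 2,4,6-triisopropylbenzoic acid
Product: 2 ethyl 2,4,6-triisopropylbenzoate
Conditions: EtI, K2CO3, DMF, 50 °C
Reagents that add atoms: iodoethane CCI
Why: SN2 O-alkylation of the carboxylate avoids the sterically blocked acyl carbon of this hindered acid; no stereocentre is formed.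

Step 2
Reactants: 2 ethyl 2,4,6-triisopropylbenzoate
Product: 4 (R)-1-(trimethylstannyl)ethyl 2,4,6-triisopropylbenzoate, via lithiated benzoate 3 (not isolated)
Conditions: sBuLi, (+)-sparteine, Et2O, −78 °C; Me3SnCl, −78 °C → rt; recrystallisation from MeOH
Reagents that add atoms: chlorotrimethylstannane C[Sn](C)(C)Cl; sec-butyllithium [Li]C(C)CC (its lithium stays only in 3)
Why: Hoppe-type sparteine-mediated asymmetric deprotonation gives the configurationally stable (R)-organolithium 3 as its (+)-sparteine complex, which is stannylated with retention, and one recrystallisation should bring 4 to >99:1 er.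

Step 3
Reactants: 5 (S)-1-bromo-2-methylbutane
Product: 7 (R)-4,4,5,5-tetramethyl-2-(2-methylbutyl)-1,3,2-dioxaborolane, via Grignard reagent 6 (not isolated)
Conditions: Mg, THF, 40 °C; iPrOBpin, −78 °C → rt
Reagents that add atoms: 2-isopropoxy-4,4,5,5-tetramethyl-1,3,2-dioxaborolane CC(C)OB1OC(C)(C)C(C)(C)O1; magnesium [Mg] (stays only in 6)
Why: Grignard formation followed by substitution at boron; the first stereocentre comes from the chiral pool, sits β to the metal and is untouched (the descriptor changes from S to R only through the CIP priorities).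

Step 4
Reactants: 7 (R)-4,4,5,5-tetramethyl-2-(2-methylbutyl)-1,3,2-dioxaborolane; 4 (R)-1-(trimethylstannyl)ethyl 2,4,6-triisopropylbenzoate
Product: 11 2-[(2R,4S)-2,4-dimethylhexyl]-4,4,5,5-tetramethyl-1,3,2-dioxaborolane, via lithium boronate complex 8 (not isolated), via secondary boronic ester 9 (not isolated), via chloromethyl boronate complex 10 (not isolated)
Conditions: 4, nBuLi, Et2O, −78 °C; 7, −78 → 35 °C; then BrCH2Cl, nBuLi, −78 °C → rt
Reagents that add atoms: bromochloromethane ClCBr; n-butyllithium [Li]CCCC (its lithium stays only in 8 and 10)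
Why: Lithiation–borylation: tin–lithium exchange on 4 releases the diamine-free (R)-lithiated benzoate with retention, it adds to boron with retention to give 8, the 1,2-metallate rearrangement with inversion at the carbenoid carbon sets the new CH(CH3) centre syn to the existing one under reagent control, and the telescoped Matteson homologation with LiCH2Cl through 10 inserts the CH2 spacer with retention at the migrating carbon.

Step 5
Reactants: 11 2-[(2R,4S)-2,4-dimethylhexyl]-4,4,5,5-tetramethyl-1,3,2-dioxaborolane; 4 (R)-1-(trimethylstannyl)ethyl 2,4,6-triisopropylbenzoate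
Product: 15 4,4,5,5-tetramethyl-2-[(2R,4R,6S)-2,4,6-trimethyloctyl]-1,3,2-dioxaborolane, via lithium boronate complex 12 (not isolated), via secondary boronic ester 13 (not isolated), via chloromethyl boronate complex 14 (not isolated)
Conditions: 4, nBuLi, Et2O, −78 °C; 11, −78 → 35 °C; then BrCH2Cl, nBuLi, −78 °C → rt
Reagents that add atoms: bromochloromethane ClCBr; n-butyllithium [Li]CCCC (its lithium stays only in 12 and 14)
Why: The same lithiation–borylation and Matteson pair with a fresh portion of the carbenoid made from 4; because the carbenoid configuration alone decides the new centre, the same (R)-reagent again gives the syn relationship whatever the substrate stereochemistry.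

Step 6
Reactants: 15 4,4,5,5-tetramethyl-2-[(2R,4R,6S)-2,4,6-trimethyloctyl]-1,3,2-dioxaborolane; 4 (R)-1-(trimethylstannyl)ethyl 2,4,6-triisopropylbenzoate
Product: 17 4,4,5,5-tetramethyl-2-[(2S,4R,6S,8S)-4,6,8-trimethyldecan-2-yl]-1,3,2-dioxaborolane, via lithium boronate complex 16 (not isolated)
Conditions: 4, nBuLi, Et2O, −78 °C; 15, −78 → 35 °C
Reagents that add atoms: n-butyllithium [Li]CCCC (its lithium stays only in 16)
Why: A third lithiation–borylation (retention at boron, inversion at the carbenoid carbon in the 1,2-shift of 16) sets the fourth methyl centre, giving the all-syn array with boron on the last stereocentre.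

Step 7
Reactants: 17 4,4,5,5-tetramethyl-2-[(2S,4R,6S,8S)-4,6,8-trimethyldecan-2-yl]-1,3,2-dioxaborolane
Product: 20 (3S,5S,7S,9S)-3,5,7,9-tetramethylundec-1-ene, via vinyl boronate complex 18 (not isolated), via iodo boronic ester 19 (not isolated)
Conditions: CH2=CHMgBr, THF/DMSO, rt; I2, THF, 0 °C; NaOMe, MeOH, 0 °C → rt
Reagents that add atoms: vinylmagnesium bromide C=C[Mg]Br (its magnesium and bromine stay only in 18); iodine II (stays only in 19)
Why: Zweifel olefination: iodination of the vinyl boronate triggers 1,2-migration of the secondary alkyl group with retention, and methoxide-induced anti elimination of boron and iodide gives the terminal alkene with the stereocentre intact.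

Step 8
Reactants: 20 (3S,5S,7S,9S)-3,5,7,9-tetramethylundec-1-ene; 21 methyl 7-bromoheptanoate
Product: 23 methyl (10R,12R,14S,16S)-10,12,14,16-tetramethyloctadecanoate, via alkyl borane 22 (not isolated)
Conditions: 9-BBN, THF, rt; then 21, Pd(OAc)2 (4 mol %), PCy3 (8 mol %), K3PO4·H2O, THF, rt
Reagents that add atoms: 9-borabicyclo[3.3.1]nonane B1C2CCCC1CCC2 (its boron stays only in 22)
Why: Anti-Markovnikov hydroboration followed by alkyl–alkyl Suzuki–Miyaura coupling under Fu-type conditions (divalent palladium reduced in the flask to zerovalent palladium, with PCy3 suppressing β-hydride elimination), which tolerates the ester and touches no stereocentre.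

Step 9
Reactants: 23 methyl (10R,12R,14S,16S)-10,12,14,16-tetramethyloctadecanoate; 24 4-hydroxy-3,6-dimethyl-2H-pyran-2-one
Product: 26 4-hydroxy-3-methyl-6-[(11R,13R,15S,17S)-11,13,15,17-tetramethyl-2-oxononadecyl]-2H-pyran-2-one, via pyranone dianion 25 (not isolated)
Conditions: 24 (3 equiv), LiN(iPr)2 (6.5 equiv), THF/DMPU, −78 → 0 °C; 23, 0 °C → rt; 1 M HCl
Reagents that add atoms: lithium diisopropylamide [Li]N(C(C)C)C(C)C (its lithium stays only in 25)
Why: Claisen-type C-acylation at the most basic carbon of the dianion (the 6-methyl group), with excess dianion taking up the acidic proton of the product; the stereocentres are remote and not epimerisable.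

Step 10
Reactants: 26 4-hydroxy-3-methyl-6-[(11R,13R,15S,17S)-11,13,15,17-tetramethyl-2-oxononadecyl]-2H-pyran-2-one
Product: 29 4-methyl-5-[(9R,11R,13S,15S)-9,11,13,15-tetramethylheptadecyl]benzene-1,3-diol, via trioxo acid 27 (not isolated), via cyclohexenedione acid 28 (not isolated)
Conditions: 2 M KOH, H2O/1,4-dioxane, Ar, rt → 45 °C; then 6 M HCl to pH 1, 50 °C
Reagents that add atoms: potassium hydroxide [K+].[OH-] (its oxygen stays only in 27 and 28)
Why: Proposed new method: hydroxide opens the lactone to the 2-methyl-3,5,7-trioxo carboxylate 27, whose C2 (the only carbon between a ketone and the carboxylate) adds to the C7 ketone in an intramolecular aldol addition while Claisen closure onto a carboxylate is impossible, E1cB dehydration gives 28, and on acidification the quaternary β-keto acid loses CO2 with aromatisation, as in the aldol/decarboxylation of the type 3 polyketide synthases; the closest known reaction type is the aqueous-base aldol conversion of 6-(2-oxoalkyl)-4-hydroxy-2-pyranones (tetraacetic acid lactone) into orsellinic-type acids, extended here to a 2-methyl chain; no stereocentre is formed or endangered.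

Step 11
Reactants: 29 4-methyl-5-[(9R,11R,13S,15S)-9,11,13,15-tetramethylheptadecyl]benzene-1,3-diol
Product: 30 2-hydroxy-5-methyl-6-[(9R,11R,13S,15S)-9,11,13,15-tetramethylheptadecyl]cyclohexa-2,5-diene-1,4-dione
Conditions: (KSO3)2NO, KH2PO4, H2O/acetone, 0 °C → rt
Reagents that add atoms: potassium nitrosodisulfonate [K+].[K+].[O]N(S(=O)(=O)[O-])S(=O)(=O)[O-]
Why: Teuber oxidation converts the phenol OH with a free para position (the one next to the ring methyl) into the para-quinone and leaves the second OH as the vinylogous acid; attack through the other OH gives the same compound as its tautomer.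

Step 12
Reactants: 30 2-hydroxy-5-methyl-6-[(9R,11R,13S,15S)-9,11,13,15-tetramethylheptadecyl]cyclohexa-2,5-diene-1,4-dione
Product: 31 2-methoxy-5-methyl-6-[(9R,11R,13S,15S)-9,11,13,15-tetramethylheptadecyl]cyclohexa-2,5-diene-1,4-dione
Conditions: MeOH, H2SO4 (cat.), rt
Reagents that add atoms: methanol CO
Why: Acid-catalysed vinylogous Fischer etherification (addition–elimination of MeOH at the hydroxy-bearing quinone carbon) is reversible and settles on the more stable 2-methoxy-1,4-quinone instead of the ortho-quinone ether; the only free OH is the one to be methylated.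

**Compound list**
1 | 2,4,6-triisopropylbenzoic acid | OC(=O)c1c(C(C)C)cc(C(C)C)cc1C(C)C | starting material
2 | ethyl 2,4,6-triisopropylbenzoate | CCOC(=O)c1c(C(C)C)cc(C(C)C)cc1C(C)C | intermediate
3 | (R)-1-lithioethyl 2,4,6-triisopropylbenzoate ((+)-sparteine complex in the flask) | C[C@@H]([Li])OC(=O)c1c(C(C)C)cc(C(C)C)cc1C(C)C | intermediate
4 | (R)-1-(trimethylstannyl)ethyl 2,4,6-triisopropylbenzoate | C[C@@H]([Sn](C)(C)C)OC(=O)c1c(C(C)C)cc(C(C)C)cc1C(C)C | intermediate
5 | (S)-1-bromo-2-methylbutane | CC[C@H](C)CBr | starting material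
6 | (S)-(2-methylbutyl)magnesium bromide | CC[C@H](C)C[Mg]Br | intermediate
7 | (R)-4,4,5,5-tetramethyl-2-(2-methylbutyl)-1,3,2-dioxaborolane | CC[C@H](C)CB1OC(C)(C)C(C)(C)O1 | intermediate
8 | lithium 4,4,5,5-tetramethyl-2-[(2R)-2-methylbutyl]-2-[(1R)-1-(2,4,6-triisopropylbenzoyloxy)ethyl]-1,3,2-dioxaborolan-2-uide | CC[C@H](C)C[B-]1([C@H](C)OC(=O)c2c(C(C)C)cc(C(C)C)cc2C(C)C)OC(C)(C)C(C)(C)O1.[Li+] | intermediate
9 | 4,4,5,5-tetramethyl-2-[(2S,4S)-4-methylhexan-2-yl]-1,3,2-dioxaborolane | CC[C@H](C)C[C@H](C)B1OC(C)(C)C(C)(C)O1 | intermediate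
10 | lithium 2-(chloromethyl)-4,4,5,5-tetramethyl-2-[(2S,4S)-4-methylhexan-2-yl]-1,3,2-dioxaborolan-2-uide | CC[C@H](C)C[C@H](C)[B-]1(CCl)OC(C)(C)C(C)(C)O1.[Li+] | intermediate
11 | 2-[(2R,4S)-2,4-dimethylhexyl]-4,4,5,5-tetramethyl-1,3,2-dioxaborolane | CC[C@H](C)C[C@H](C)CB1OC(C)(C)C(C)(C)O1 | intermediate
12 | lithium 2-[(2R,4S)-2,4-dimethylhexyl]-4,4,5,5-tetramethyl-2-[(1R)-1-(2,4,6-triisopropylbenzoyloxy)ethyl]-1,3,2-dioxaborolan-2-uide | CC[C@H](C)C[C@H](C)C[B-]1([C@H](C)OC(=O)c2c(C(C)C)cc(C(C)C)cc2C(C)C)OC(C)(C)C(C)(C)O1.[Li+] | intermediate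
13 | 2-[(2S,4R,6S)-4,6-dimethyloctan-2-yl]-4,4,5,5-tetramethyl-1,3,2-dioxaborolane | CC[C@H](C)C[C@H](C)C[C@H](C)B1OC(C)(C)C(C)(C)O1 | intermediate
14 | lithium 2-(chloromethyl)-2-[(2S,4R,6S)-4,6-dimethyloctan-2-yl]-4,4,5,5-tetramethyl-1,3,2-dioxaborolan-2-uide | CC[C@H](C)C[C@H](C)C[C@H](C)[B-]1(CCl)OC(C)(C)C(C)(C)O1.[Li+] | intermediate
15 | 4,4,5,5-tetramethyl-2-[(2R,4R,6S)-2,4,6-trimethyloctyl]-1,3,2-dioxaborolane | CC[C@H](C)C[C@H](C)C[C@H](C)CB1OC(C)(C)C(C)(C)O1 | intermediate
16 | lithium 4,4,5,5-tetramethyl-2-[(1R)-1-(2,4,6-triisopropylbenzoyloxy)ethyl]-2-[(2R,4R,6S)-2,4,6-trimethyloctyl]-1,3,2-dioxaborolan-2-uide | CC[C@H](C)C[C@H](C)C[C@H](C)C[B-]1([C@H](C)OC(=O)c2c(C(C)C)cc(C(C)C)cc2C(C)C)OC(C)(C)C(C)(C)O1.[Li+] | intermediate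
17 | 4,4,5,5-tetramethyl-2-[(2S,4R,6S,8S)-4,6,8-trimethyldecan-2-yl]-1,3,2-dioxaborolane | CC[C@H](C)C[C@H](C)C[C@H](C)C[C@H](C)B1OC(C)(C)C(C)(C)O1 | intermediate
18 | bromomagnesium 2-ethenyl-4,4,5,5-tetramethyl-2-[(2S,4R,6S,8S)-4,6,8-trimethyldecan-2-yl]-1,3,2-dioxaborolan-2-uide | CC[C@H](C)C[C@H](C)C[C@H](C)C[C@H](C)[B-]1(C=C)OC(C)(C)C(C)(C)O1.[Mg+]Br | intermediate
19 | 2-[(3S,5S,7S,9S)-1-iodo-3,5,7,9-tetramethylundecan-2-yl]-4,4,5,5-tetramethyl-1,3,2-dioxaborolane (C2 epimers) | CC[C@H](C)C[C@H](C)C[C@H](C)C[C@H](C)C(CI)B1OC(C)(C)C(C)(C)O1 | intermediate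
20 | (3S,5S,7S,9S)-3,5,7,9-tetramethylundec-1-ene | CC[C@H](C)C[C@H](C)C[C@H](C)C[C@H](C)C=C | intermediate
21 | methyl 7-bromoheptanoate | COC(=O)CCCCCCBr | starting material
22 | 9-[(3R,5R,7S,9S)-3,5,7,9-tetramethylundecyl]-9-borabicyclo[3.3.1]nonane | CC[C@H](C)C[C@H](C)C[C@H](C)C[C@H](C)CCB1C2CCCC1CCC2 | intermediate
23 | methyl (10R,12R,14S,16S)-10,12,14,16-tetramethyloctadecanoate | CC[C@H](C)C[C@H](C)C[C@H](C)C[C@H](C)CCCCCCCCC(=O)OC | intermediate
24 | 4-hydroxy-3,6-dimethyl-2H-pyran-2-one | CC1=CC(O)=C(C)C(=O)O1 | starting material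
25 | lithium 6-(lithiomethyl)-3-methyl-2-oxo-2H-pyran-4-olate (dianion of 24) | [Li]CC1=CC(O[Li])=C(C)C(=O)O1 | intermediate
26 | 4-hydroxy-3-methyl-6-[(11R,13R,15S,17S)-11,13,15,17-tetramethyl-2-oxononadecyl]-2H-pyran-2-one | CC[C@H](C)C[C@H](C)C[C@H](C)C[C@H](C)CCCCCCCCC(=O)CC1=CC(O)=C(C)C(=O)O1 | intermediate
27 | (16R,18R,20S,22S)-2,16,18,20,22-pentamethyl-3,5,7-trioxotetracosanoic acid (C2 epimers; potassium salt in the flask) | CC[C@H](C)C[C@H](C)C[C@H](C)C[C@H](C)CCCCCCCCC(=O)CC(=O)CC(=O)C(C)C(=O)O | intermediate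
28 | 1-methyl-2,4-dioxo-6-[(9R,11R,13S,15S)-9,11,13,15-tetramethylheptadecyl]cyclohex-5-ene-1-carboxylic acid (C1 epimers; potassium salt in the flask) | CC[C@H](C)C[C@H](C)C[C@H](C)C[C@H](C)CCCCCCCCC1=CC(=O)CC(=O)C1(C)C(=O)O | intermediate
29 | 4-methyl-5-[(9R,11R,13S,15S)-9,11,13,15-tetramethylheptadecyl]benzene-1,3-diol | CC[C@H](C)C[C@H](C)C[C@H](C)C[C@H](C)CCCCCCCCc1cc(O)cc(O)c1C | intermediate
30 | 2-hydroxy-5-methyl-6-[(9R,11R,13S,15S)-9,11,13,15-tetramethylheptadecyl]cyclohexa-2,5-diene-1,4-dione | CC[C@H](C)C[C@H](C)C[C@H](C)C[C@H](C)CCCCCCCCC1=C(C)C(=O)C=C(O)C1=O | intermediate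
31 | 2-methoxy-5-methyl-6-[(9R,11R,13S,15S)-9,11,13,15-tetramethylheptadecyl]cyclohexa-2,5-diene-1,4-dione (CNP0330767.1) | CC[C@H](C)C[C@H](C)C[C@H](C)C[C@H](C)CCCCCCCCC1=C(C)C(=O)C=C(OC)C1=O | target

**Step count and risks**

Total steps: 12. Longest linear sequence: 11 (steps 1, 2 and 4–12, counted from acid 1 through stannane 4; step 3 supplies boronic ester 7 to step 4). The four stereocentres are set in steps 3 (chiral pool), 4, 5 and 6; none is next to an acidic position afterwards.

Step 10 (most likely to fail). The aldol addition has to create a quaternary carbon. Competing paths are closure from the side-chain α-carbon onto C3 (this by-product keeps its carboxyl and is removed by a bicarbonate wash) and early decarboxylation to a triketone that cyclises unselectively. The fallback sets out from 23 and comes back at 29. Ester 23 is acylated as in step 9, but with lithium 6-(lithiomethyl)-2-oxo-2H-pyran-4-olate F1, made from commercial 4-hydroxy-6-methyl-2H-pyran-2-one and LiN(iPr)2. This gives 4-hydroxy-6-[(11R,13R,15S,17S)-11,13,15,17-tetramethyl-2-oxononadecyl]-2H-pyran-2-one F2. Aqueous KOH opens it to (16R,18R,20S,22S)-16,18,20,22-tetramethyl-3,5,7-trioxotetracosanoic acid F3, which closes by the known aldol mode, with no quaternary carbon, to 2,4-dihydroxy-6-[(9R,11R,13S,15S)-9,11,13,15-tetramethylheptadecyl]benzoic acid F4. BH3·SMe2 reduces the carboxyl to 4-(hydroxymethyl)-5-[(9R,11R,13S,15S)-9,11,13,15-tetramethylheptadecyl]benzene-1,3-diol F5, and Et3SiH/CF3CO2H removes the benzylic oxygen by ionic hydrogenation through the quinone methide cation to give 29.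

Step 9. The dianion may deprotonate the enolisable aliphatic ester instead of acylating, and its lithium salts are poorly soluble. The fallback sets out from 23 and comes back at 26. iBu2AlH (toluene, −78 °C) gives (10R,12R,14S,16S)-10,12,14,16-tetramethyloctadecanal F6. Dianion 25 adds to this aldehyde in an aldol-type addition, which is faster than any proton transfer, to give 4-hydroxy-6-[(11R,13R,15S,17S)-2-hydroxy-11,13,15,17-tetramethylnonadecyl]-3-methyl-2H-pyran-2-one F7 as a mixture of carbinol epimers. Dess–Martin periodinane oxidises the carbinol to 26.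

Step 12. Methanol may add to the quinone, or the ortho-quinone ether may form. The fallback sets out from 30 and comes back at 31. Na2S2O4 reduces 30 to 5-methyl-6-[(9R,11R,13S,15S)-9,11,13,15-tetramethylheptadecyl]benzene-1,2,4-triol F8, which is methylated in the same flask (Me2SO4, K2CO3, acetone) to 1,2,5-trimethoxy-4-methyl-3-[(9R,11R,13S,15S)-9,11,13,15-tetramethylheptadecyl]benzene F9. (NH4)2Ce(NO3)6 in MeCN/H2O then removes the two para-related methyl groups oxidatively; this gives the para-quinone 31 with the third methoxy group left where the target has it.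

**Further compounds**
F1 | step 10 | lithium 6-(lithiomethyl)-2-oxo-2H-pyran-4-olate | [Li]CC1=CC(O[Li])=CC(=O)O1
F2 | step 10 | 4-hydroxy-6-[(11R,13R,15S,17S)-11,13,15,17-tetramethyl-2-oxononadecyl]-2H-pyran-2-one | CC[C@H](C)C[C@H](C)C[C@H](C)C[C@H](C)CCCCCCCCC(=O)CC1=CC(O)=CC(=O)O1
F3 | step 10 | (16R,18R,20S,22S)-16,18,20,22-tetramethyl-3,5,7-trioxotetracosanoic acid | CC[C@H](C)C[C@H](C)C[C@H](C)C[C@H](C)CCCCCCCCC(=O)CC(=O)CC(=O)CC(=O)O
F4 | step 10 | 2,4-dihydroxy-6-[(9R,11R,13S,15S)-9,11,13,15-tetramethylheptadecyl]benzoic acid | CC[C@H](C)C[C@H](C)C[C@H](C)C[C@H](C)CCCCCCCCc1cc(O)cc(O)c1C(=O)O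
F5 | step 10 | 4-(hydroxymethyl)-5-[(9R,11R,13S,15S)-9,11,13,15-tetramethylheptadecyl]benzene-1,3-diol | CC[C@H](C)C[C@H](C)C[C@H](C)C[C@H](C)CCCCCCCCc1cc(O)cc(O)c1CO
F6 | step 9 | (10R,12R,14S,16S)-10,12,14,16-tetramethyloctadecanal | CC[C@H](C)C[C@H](C)C[C@H](C)C[C@H](C)CCCCCCCCC=O
F7 | step 9 | 4-hydroxy-6-[(11R,13R,15S,17S)-2-hydroxy-11,13,15,17-tetramethylnonadecyl]-3-methyl-2H-pyran-2-one (carbinol epimers) | CC[C@H](C)C[C@H](C)C[C@H](C)C[C@H](C)CCCCCCCCC(O)CC1=CC(O)=C(C)C(=O)O1
F8 | step 12 | 5-methyl-6-[(9R,11R,13S,15S)-9,11,13,15-tetramethylheptadecyl]benzene-1,2,4-triol | CC[C@H](C)C[C@H](C)C[C@H](C)C[C@H](C)CCCCCCCCc1c(C)c(O)cc(O)c1O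
F9 | step 12 | 1,2,5-trimethoxy-4-methyl-3-[(9R,11R,13S,15S)-9,11,13,15-tetramethylheptadecyl]benzene | CC[C@H](C)C[C@H](C)C[C@H](C)C[C@H](C)CCCCCCCCc1c(C)c(OC)cc(OC)c1OC
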